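## Retrosynthetic overview

1. Target 15 ← fluoride desilylation of 14 ← hydrolysis of the 2-aryl-1,3-dithiane 13, which carries the aroyl carbonyl in masked form.
2. The oxolane ring (the only ring built for the target, formed last) ← acid-mediated benzylic C2–O1 closure of triol 12, placing the aryl group trans to C3.
3. Triol 12 ← LiAlH4 reduction of lactone acetal 11, which releases the menthol auxiliary.
4. 11 ← key step: intermolecular Michael addition of lithiated dithiane 9 to (5R)-menthyloxybutenolide 8 (C4–C bond), then intermolecular aldol of enolate 10 with aldehyde 2 (C3–C2 bond).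
5. 2 and 3 ← syringaldehyde; butenolide ring of 8 (formed first, later sacrificed) ← furfural + (−)-menthol.

Abbreviation and assumption: ArT = 3,5-dimethoxy-4-[(triisopropylsilyl)oxy]phenyl. The carbinol epimers of 11 and 12 are carried together because that centre is re-set in step 7.

## Route

**Step 1**
Reactants: 1 syringaldehyde (4-hydroxy-3,5-dimethoxybenzaldehyde)
Product: 2 3,5-dimethoxy-4-[(triisopropylsilyl)oxy]benzaldehyde
Conditions: TIPSCl (1.2 equiv), imidazole (2.5 equiv), DMF, rt, 12 h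
Reagents that add atoms: chlorotriisopropylsilane (TIPSCl), CC(C)[Si](Cl)(C(C)C)C(C)C
Why: Imidazole-promoted O-silylation of the acidic phenol gives a hindered aryl TIPS ether that survives n-BuLi, LiAlH4 and sulfonic acid and is removed by fluoride at the end (protecting-group installation).

**Step 2**
Reactants: 2 3,5-dimethoxy-4-[(triisopropylsilyl)oxy]benzaldehyde
Product: 3 2-(ArT)-1,3-dithiane
Conditions: HS(CH2)3SH (1.1 equiv), BF3·OEt2 (0.1 equiv), CH2Cl2, 0 °C → rt
Reagents that add atoms: propane-1,3-dithiol, SCCCS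
Why: Lewis-acid-catalysed dithioacetalisation converts the aldehyde into an acyl-anion equivalent (umpolung) whose carbon later becomes the ketone carbon.

**Step 3**
Reactants: 4 furfural
Product: 6 5-hydroxyfuran-2(5H)-one (racemic), via furfural endoperoxide 5 (not isolated)
Conditions: O2, rose bengal (C20H2Cl4I4Na2O5, 0.5 mol %), visible light, MeOH, 20 °C; evaporate
Reagents that add atoms: dioxygen, O=O
Why: Dye-sensitised singlet-oxygen [4+2] photooxygenation of the furan gives endoperoxide 5, which methanol cleaves at the formyl group (as methyl formate) to the γ-hydroxybutenolide.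

**Step 4**
Reactants: 6 5-hydroxyfuran-2(5H)-one; 7 (−)-menthol [(1R,2S,5R)-2-isopropyl-5-methylcyclohexanol]
Product: 8 (5R)-5-{[(1R,2S,5R)-2-isopropyl-5-methylcyclohexyl]oxy}furan-2(5H)-one
Conditions: CSA (5 mol %), PhMe, reflux, Dean–Stark; crystallise from petroleum ether, −20 °C; mother liquor re-equilibrated with CSA and recrystallised
Reagents that add atoms: none
Why: Acid-catalysed acetalisation gives both C5 epimers, which interconvert under acid, and the (5R) epimer crystallises selectively, so C5 is set by crystallisation-induced diastereomer enrichment.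

**Step 5 (key step)**
Reactants: 3 2-(ArT)-1,3-dithiane; 8 (5R)-5-menthyloxyfuran-2(5H)-one; 2 3,5-dimethoxy-4-[(triisopropylsilyl)oxy]benzaldehyde
Product: 11 (3S,4R,5R)-4-[2-(ArT)-1,3-dithian-2-yl]-3-[hydroxy(ArT)methyl]-5-[(1R,2S,5R)-menthyloxy]dihydrofuran-2(3H)-one (both carbinol epimers), via 2-lithio-1,3-dithiane 9 (not isolated), via lithium lactone enolate 10 (not isolated)
Conditions: 3, n-BuLi (1.05 equiv), THF, −78 → −20 °C, 1.5 h; 8 (1.0 equiv), −78 °C, 1 h; 2 (1.2 equiv), −78 °C, 2 h; AcOH/THF quench at −78 °C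
Reagents that add atoms: none
Why: Tandem Michael addition–aldol reaction: the soft aryl-dithiane anion adds 1,4 to the butenolide anti to the menthyloxy group (sets C4 as R), and enolate 10 is trapped by aldehyde 2 anti to the new C4 substituent (sets C3 as S, trans,trans-lactone); the carbinol centre forms unselectively and is corrected in step 7.

**Step 6**
Reactants: 11 the aldol adduct
Product: 12 (2R,3R)-2-[2-(ArT)-1,3-dithian-2-yl]-3-[hydroxy(ArT)methyl]butane-1,4-diol (both carbinol epimers)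
Conditions: LiAlH4 (3 equiv), THF, 0 °C → rt, 2 h; H2O, 15% aq. NaOH, H2O
Reagents that add atoms: none
Why: Hydride reduction of the lactone carbonyl, then of the C5 aldehyde unveiled when the hemiacetal alkoxide expels menthoxide, turns both termini into CH2OH without touching the two stereocentres (lactone/acetal reduction with auxiliary recovery).

**Step 7**
Reactants: 12 the triol
Product: 13 [(2S,3R,4R)-2-(ArT)-4-[2-(ArT)-1,3-dithian-2-yl]oxolan-3-yl]methanol
Conditions: p-TsOH·H2O (0.2 equiv), CH2Cl2, 0 °C → rt, monitored by TLC; sat. NaHCO3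
Reagents that add atoms: none
Why: Acid-catalysed SN1 cycloetherification: both carbinol epimers ionise to the same benzylic cation, which the C4-bound primary hydroxyl captures as a five-membered ring (the other primary OH could only form an oxetane), giving the aryl group trans to both the C3 and C4 substituents (C2 = S) under kinetic and thermodynamic control.

**Step 8**
Reactants: 13 the oxolane dithiane
Product: 14 [(2S,3R,4R)-2-(ArT)-3-(hydroxymethyl)oxolan-4-yl](ArT)methanone (oxolane numbered O1, C2 aryl, C3 CH2OH, C4 aroyl)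
Conditions: Hg(ClO4)2·3H2O (2.2 equiv), CaCO3 (4 equiv), THF/H2O (5:1), 0 °C, 20 min; filter through Celite
Reagents that add atoms: water, O
Why: Thiophilic divalent mercury activates the dithioacetal for hydrolysis to the aryl ketone, and the CaCO3 buffer and low temperature protect the epimerisable C4 centre, cis to CH2OH, from enolisation (dithiane deprotection).

**Step 9**
Reactants: 14 the bis-silyl ketone
Product: 15 ciwujiatone, [(2S,3R,4R)-2-(4-hydroxy-3,5-dimethoxyphenyl)-3-(hydroxymethyl)oxolan-4-yl](4-hydroxy-3,5-dimethoxyphenyl)methanone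
Conditions: TBAF (2.5 equiv), AcOH (2.5 equiv), THF, 0 °C, 1 h
Reagents that add atoms: none
Why: Fluoride cleaves both aryl Si–O bonds, and the acetic acid buffer prevents base-induced C4 epimerisation or retro-oxa-Michael opening of the β-alkoxy ketone (silyl ether deprotection).

## Compound list

1 | syringaldehyde | COc1cc(C=O)cc(OC)c1O | starting material
2 | 3,5-dimethoxy-4-[(triisopropylsilyl)oxy]benzaldehyde | COc1cc(C=O)cc(OC)c1O[Si](C(C)C)(C(C)C)C(C)C | intermediate
3 | 2-{3,5-dimethoxy-4-[(triisopropylsilyl)oxy]phenyl}-1,3-dithiane | COc1cc(C2SCCCS2)cc(OC)c1O[Si](C(C)C)(C(C)C)C(C)C | intermediate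
4 | furfural | O=Cc1ccco1 | starting material
5 | furfural endoperoxide, 2,3,7-trioxabicyclo[2.2.1]hept-5-ene-1-carbaldehyde (racemic, not isolated) | O=CC12C=CC(OO1)O2 | intermediate
6 | 5-hydroxyfuran-2(5H)-one (racemic) | OC1OC(=O)C=C1 | intermediate
7 | (−)-menthol, (1R,2S,5R) | CC(C)[C@@H]1CC[C@@H](C)C[C@H]1O | starting material
8 | (5R)-5-[(1R,2S,5R)-menthyloxy]furan-2(5H)-one | CC(C)[C@@H]1CC[C@@H](C)C[C@H]1O[C@H]1C=CC(=O)O1 | intermediate
9 | 2-lithio-2-(ArT)-1,3-dithiane (not isolated) | [Li]C1(c2cc(OC)c(O[Si](C(C)C)(C(C)C)C(C)C)c(OC)c2)SCCCS1 | intermediate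
10 | lithium (4R,5R)-4-[2-(ArT)-1,3-dithian-2-yl]-5-menthyloxy-4,5-dihydrofuran-2-olate (not isolated) | [Li]OC1=C[C@@H](C2(c3cc(OC)c(O[Si](C(C)C)(C(C)C)C(C)C)c(OC)c3)SCCCS2)[C@H](O[C@@H]2C[C@H](C)CC[C@H]2C(C)C)O1 | intermediate
11 | (3S,4R,5R)-4-[2-(ArT)-1,3-dithian-2-yl]-3-[hydroxy(ArT)methyl]-5-[(1R,2S,5R)-menthyloxy]dihydrofuran-2(3H)-one, both carbinol epimers | O=C1O[C@@H](O[C@@H]2C[C@H](C)CC[C@H]2C(C)C)[C@H](C2(c3cc(OC)c(O[Si](C(C)C)(C(C)C)C(C)C)c(OC)c3)SCCCS2)[C@H]1C(O)c1cc(OC)c(O[Si](C(C)C)(C(C)C)C(C)C)c(OC)c1 | intermediate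
12 | (2R,3R)-2-[2-(ArT)-1,3-dithian-2-yl]-3-[hydroxy(ArT)methyl]butane-1,4-diol, both carbinol epimers | OC[C@H](C1(c2cc(OC)c(O[Si](C(C)C)(C(C)C)C(C)C)c(OC)c2)SCCCS1)[C@H](CO)C(O)c1cc(OC)c(O[Si](C(C)C)(C(C)C)C(C)C)c(OC)c1 | intermediate
13 | [(2S,3R,4R)-2-(ArT)-4-[2-(ArT)-1,3-dithian-2-yl]oxolan-3-yl]methanol | OC[C@@H]1[C@@H](c2cc(OC)c(O[Si](C(C)C)(C(C)C)C(C)C)c(OC)c2)OC[C@@H]1C1(c2cc(OC)c(O[Si](C(C)C)(C(C)C)C(C)C)c(OC)c2)SCCCS1 | intermediate
14 | [(2S,3R,4R)-2-(ArT)-3-(hydroxymethyl)oxolan-4-yl](ArT)methanone | OC[C@@H]1[C@@H](c2cc(OC)c(O[Si](C(C)C)(C(C)C)C(C)C)c(OC)c2)OC[C@@H]1C(=O)c1cc(OC)c(O[Si](C(C)C)(C(C)C)C(C)C)c(OC)c1 | intermediate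
15 | ciwujiatone | COc1cc(C(=O)[C@H]2CO[C@H](c3cc(OC)c(O)c(OC)c3)[C@H]2CO)cc(OC)c1O | target

## Step count and risks

Total steps: 9. Longest linear sequence: 7 steps (1, 2, 5, 6, 7, 8, 9; the branch 3, 4, 5, 6, 7, 8, 9 is equally long).

**Step 5 (three-component Michael–aldol).** The risk is incomplete or reversible aldol trapping of the hindered lithium enolate. The fallback sets out from 8 (with 9 generated from 3 as before). The conjugate addition is quenched at −78 °C with NH4Cl and the product is isolated as the Michael adduct (4R,5R)-4-[2-(ArT)-1,3-dithian-2-yl]-5-menthyloxydihydrofuran-2(3H)-one F1. In a separate operation F1 is deprotonated with LiN(iPr)2 (THF, −78 °C) and transmetalated with ZnCl2 to the chlorozinc lactone enolate F2. The chelated, far less reversible zinc aldol with 2 (2 equiv, −78 → −40 °C) then gives the same trans,trans adduct, and the route is rejoined at 11.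

**Step 7 (acid cyclisation).** The risks are sluggish ionisation of the silyl-protected syringyl carbinol, Friedel–Crafts closure onto the other arene, or sulfur participation. The fallback sets out from 12. Both silyl groups are removed first (TBAF/AcOH, THF, 0 °C) to give the bis-phenol triol (2R,3R)-2-[2-(4-hydroxy-3,5-dimethoxyphenyl)-1,3-dithian-2-yl]-3-[hydroxy(4-hydroxy-3,5-dimethoxyphenyl)methyl]butane-1,4-diol F3. Its free para-hydroxybenzylic alcohol closes through a para-quinone methide (intramolecular oxa-Michael) under very mild acid (PPTS cat., MeCN, 40 °C) to the bis-phenol oxolane dithiane [(2S,3R,4R)-2-(4-hydroxy-3,5-dimethoxyphenyl)-4-[2-(4-hydroxy-3,5-dimethoxyphenyl)-1,3-dithian-2-yl]oxolan-3-yl]methanol F4, again with the aryl group trans. Hydrolysis of F4 with Hg(ClO4)2/CaCO3 (THF/H2O, 0 °C) delivers the target directly, so the route is rejoined at 15 and compounds 13 and 14 are bypassed.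

**Step 8 (dithiane hydrolysis).** The risks are incomplete cleavage of the hindered dithiane or damage to the β-alkoxy ketone. The fallback sets out from 13. One sulfur is oxidised selectively (mCPBA, 1.0 equiv, CH2Cl2, −78 °C) to the dithiane 1-oxide F5 (mixture of sulfoxide diastereomers). The activated monosulfoxide is then hydrolysed under mild acid (2 M HCl, THF, 0 °C → rt), with the sulfur fragment leaving as a cyclic disulfide, and the route is rejoined at 14.

## Further compounds

F1 | step 5 | (4R,5R)-4-[2-(ArT)-1,3-dithian-2-yl]-5-[(1R,2S,5R)-menthyloxy]dihydrofuran-2(3H)-one | O=C1O[C@@H](O[C@@H]2C[C@H](C)CC[C@H]2C(C)C)[C@H](C2(c3cc(OC)c(O[Si](C(C)C)(C(C)C)C(C)C)c(OC)c3)SCCCS2)C1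
F2 | step 5 | chlorozinc (4R,5R)-4-[2-(ArT)-1,3-dithian-2-yl]-5-menthyloxy-4,5-dihydrofuran-2-olate | Cl[Zn]OC1=C[C@@H](C2(c3cc(OC)c(O[Si](C(C)C)(C(C)C)C(C)C)c(OC)c3)SCCCS2)[C@H](O[C@@H]2C[C@H](C)CC[C@H]2C(C)C)O1
F3 | step 7 | (2R,3R)-2-[2-(4-hydroxy-3,5-dimethoxyphenyl)-1,3-dithian-2-yl]-3-[hydroxy(4-hydroxy-3,5-dimethoxyphenyl)methyl]butane-1,4-diol, both carbinol epimers | OC[C@H](C1(c2cc(OC)c(O)c(OC)c2)SCCCS1)[C@H](CO)C(O)c1cc(OC)c(O)c(OC)c1
F4 | step 7 | [(2S,3R,4R)-2-(4-hydroxy-3,5-dimethoxyphenyl)-4-[2-(4-hydroxy-3,5-dimethoxyphenyl)-1,3-dithian-2-yl]oxolan-3-yl]methanol | OC[C@@H]1[C@@H](c2cc(OC)c(O)c(OC)c2)OC[C@@H]1C1(c2cc(OC)c(O)c(OC)c2)SCCCS1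
F5 | step 8 | [(2S,3R,4R)-2-(ArT)-4-[2-(ArT)-1-oxido-1,3-dithian-2-yl]oxolan-3-yl]methanol, mixture of sulfoxide diastereomers | OC[C@@H]1[C@@H](c2cc(OC)c(O[Si](C(C)C)(C(C)C)C(C)C)c(OC)c2)OC[C@@H]1C1(c2cc(OC)c(O[Si](C(C)C)(C(C)C)C(C)C)c(OC)c2)S(=O)CCCS1
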